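The cyclohexane ring (C1 = CMe2, C2 = CHBr, C3 = CH2, C4 = CHCl, C5 = alkylidene carbon, C6 = CHCl; side chain C7, C8) is opened at C3–C4 and C5–C6. Because quaternary C1 separates C2 from C6, methyl 2,2-dimethylacetoacetate can enolise only at its methyl group (C3). One tandem Michael/Dieckmann annulation adds this enolate to C4 of 2-(phenylsulfonyl)buta-1,3-diene and lets the resulting sulfonyl carbanion (C5) acylate on the ester (C6), so a keto ester and a sulfonyl diene give the whole ten-carbon skeleton. The sulfone later departs to a 2-vinyl enone that accepts chloride at C4 and bromine at C8.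

Key step: step 2

Remark: C-labels in the Why lines follow the ring numbering of the overview, not the locants of the systematic names; compounds 7 to 10 are carried as mixtures of epimers at the sulfonyl-bearing carbon, which becomes trigonal in step 6.

Step 1
Reactants: 1 buta-1,3-diene
Product: 3 2-(phenylsulfonyl)buta-1,3-diene, via organomercury chloride 2 (not isolated)
Conditions: PhSO2Na, HgCl2, DMSO/H2O, rt; then 2 M NaOH, Et2O, 0 °C; used at once
Reagents that add atoms: sodium benzenesulfinate [Na+].[O-]S(=O)c1ccccc1
Why: Sulfonylmercuration puts divalent mercury on a terminal carbon and the sulfinate on the adjacent allylic carbon, and base-induced demercurative elimination should then give the 2-sulfonyl diene.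

Step 2
Reactants: 4 methyl 2,2-dimethyl-3-oxobutanoate; 3 2-(phenylsulfonyl)buta-1,3-diene
Product: 7 2,2-dimethyl-4-(phenylsulfonyl)-4-vinylcyclohexane-1,3-dione (racemic), via lithium enolate 5 (not isolated), via lithium sulfonyl carbanion 6 (not isolated)
Conditions: LiN(iPr)2, THF, −78 °C; then 3, −78 to −20 °C; 1 M HCl work-up
Reagents that add atoms: none
Why: LiN(iPr)2 can deprotonate 4 only at the acetyl methyl group (C3) because C1 is quaternary, and enolate 5 adds in a Michael fashion to the CH2 terminus of the vinyl sulfone half of 3 (C3–C4), giving the allylic sulfonyl carbanion 6, whose sulfonyl-bearing carbon (C5) then attacks the ester carbonyl (C6) and expels methoxide (C5–C6). The closest known reaction type is the tandem Michael addition/Dieckmann (Claisen) acylation of ketone enolates with vinyl sulfones. The six-membered ring closes by 6-exo-trig acyl substitution. The only new stereocentre is the sulfonyl-bearing C5, which forms without control and is erased in step 6, so none is required. The step needs C-acylation at the sulfonyl-bearing carbon instead of the vinyl terminus of the allyl anion, which is secured because the former closes a six-membered and the latter an eight-membered ring, and it needs the adduct not to revert, which the two quaternary carbons flanking the new ketone secure by shielding it from methoxide.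

Step 3
Reactants: 7 2,2-dimethyl-4-(phenylsulfonyl)-4-vinylcyclohexane-1,3-dione
Product: 8 (3R)-3-hydroxy-2,2-dimethyl-6-(phenylsulfonyl)-6-vinylcyclohexan-1-one (both epimers at C6)
Conditions: (S)-2-methyl-CBS-oxazaborolidine (10 mol%), catecholborane, toluene, −78 to −40 °C; aqueous work-up
Reagents that add atoms: none
Why: CBS reduction, in which the catalyst tells the quaternary CMe2 flank from the CH2 flank of the C2 ketone and should give the (R)-carbinol in both C5 epimers, while the C6 ketone wedged between two quaternary carbons stays untouched and catecholborane spares the vinyl group.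

Step 4
Reactants: 8 (3R)-3-hydroxy-2,2-dimethyl-6-(phenylsulfonyl)-6-vinylcyclohexan-1-one
Product: 9 (1R)-2,2-dimethyl-3-oxo-4-(phenylsulfonyl)-4-vinylcyclohexyl chloromethanesulfonate (both epimers at C4)
Conditions: ClCH2SO2Cl, pyridine, CH2Cl2, 0 °C
Reagents that add atoms: chloromethanesulfonyl chloride ClCS(=O)(=O)Cl
Why: O-Sulfonylation of the secondary alcohol with retention at C2, the chloromethanesulfonate being a leaving group suited to SN2 displacement at hindered secondary carbons.

Step 5
Reactants: 9 (1R)-2,2-dimethyl-3-oxo-4-(phenylsulfonyl)-4-vinylcyclohexyl chloromethanesulfonate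
Product: 10 (3S)-3-bromo-2,2-dimethyl-6-(phenylsulfonyl)-6-vinylcyclohexan-1-one (both epimers at C6)
Conditions: LiBr, DMF, 60 °C
Reagents that add atoms: lithium bromide [Li+].[Br-]
Why: SN2 displacement with inversion should set the (S)-bromide at C2, the chloromethanesulfonate/bromide pair being a known type of answer to secondary carbinols next to a quaternary carbon.

Step 6
Reactants: 10 (3S)-3-bromo-2,2-dimethyl-6-(phenylsulfonyl)-6-vinylcyclohexan-1-one
Product: 11 (5S)-5-bromo-6,6-dimethyl-2-vinylcyclohex-2-en-1-one
Conditions: Pd(PPh3)4 (5 mol%), Et3N, THF, 60 °C; used crude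
Reagents that add atoms: none
Why: Zerovalent palladium should ionise the tertiary allylic sulfone to an allylpalladium (palladium dienolate) species whose only β-hydrogens sit on C4, so that β-hydride elimination gives the cross-conjugated 2-vinyl enone (palladium-catalysed elimination of an allylic leaving group to a 1,3-diene, Tsuji–Trost type).

Step 7
Reactants: 11 (5S)-5-bromo-6,6-dimethyl-2-vinylcyclohex-2-en-1-one
Product: 13 (2Z,3S,5S)-5-bromo-2-(2-bromoethylidene)-3-chloro-6,6-dimethylcyclohexan-1-one, via silyl dienol ether 12 (not isolated)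
Conditions: Me3SiCl, Et4NCl (cat.), CH2Cl2/MeCN, −40 °C; then NBS, −78 °C
Reagents that add atoms: chlorotrimethylsilane C[Si](C)(C)Cl; N-bromosuccinimide BrN1C(=O)CCC1=O
Why: Conjugate addition of chloride to C4 with O-silylation (axial attack trans to the C2 bromide, as for 5-substituted cyclohexenones) gives 2-silyloxydiene 12, which NBS should brominate at the vinylogous terminus C8 from its s-trans conformer, so that CH2Br ends anti to the carbonyl carbon and syn to C4 (halosilane 1,4-addition followed by vinylogous halogenation of a silyl dienol ether).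

Step 8
Reactants: 13 (2Z,3S,5S)-5-bromo-2-(2-bromoethylidene)-3-chloro-6,6-dimethylcyclohexan-1-one
Product: 14 (1R,2Z,3S,5S)-5-bromo-2-(2-bromoethylidene)-3-chloro-6,6-dimethylcyclohexan-1-ol
Conditions: NaBH4, CeCl3·7H2O, MeOH, −78 °C
Reagents that add atoms: none
Why: Luche 1,2-reduction, in which hydride should enter axially, anti to the axial methyl group on C1, to give the equatorial C6 alcohol cis to the C2 bromide while the allylic halides survive the cold medium.

Step 9
Reactants: 14 (1R,2Z,3S,5S)-5-bromo-2-(2-bromoethylidene)-3-chloro-6,6-dimethylcyclohexan-1-ol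
Product: 15 (1S,2E,3S,5S)-5-bromo-2-(2-bromoethylidene)-1,3-dichloro-4,4-dimethylcyclohexane
Conditions: PPh3, hexachloroacetone, CH2Cl2, −20 to 0 °C
Reagents that add atoms: hexachloroacetone O=C(C(Cl)(Cl)Cl)C(Cl)(Cl)Cl
Why: Appel-type chlorination of an allylic alcohol with triphenylphosphine/hexachloroacetone, a pair known for SN2 inversion without allylic transposition, should turn the equatorial C6 alcohol into the axial chloride cis to the C4 chloride under neutral conditions that leave the primary allylic bromide in place.

Compound list
1 | buta-1,3-diene | C=CC=C | starting material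
2 | [2-(phenylsulfonyl)but-3-en-1-yl]mercury chloride (racemic) | Cl[Hg]CC(C=C)S(=O)(=O)c1ccccc1 | intermediate
3 | 2-(phenylsulfonyl)buta-1,3-diene | C=CC(=C)S(=O)(=O)c1ccccc1 | intermediate
4 | methyl 2,2-dimethyl-3-oxobutanoate | CC(=O)C(C)(C)C(=O)OC | starting material
5 | lithium 4-methoxy-3,3-dimethyl-4-oxobut-1-en-2-olate (enolate of 4 at the acetyl methyl group) | [Li]OC(=C)C(C)(C)C(=O)OC | intermediate
6 | methyl 6-lithio-2,2-dimethyl-3-oxo-6-(phenylsulfonyl)oct-7-enoate (racemic allylic sulfonyl carbanion) | COC(=O)C(C)(C)C(=O)CCC([Li])(C=C)S(=O)(=O)c1ccccc1 | intermediate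
7 | 2,2-dimethyl-4-(phenylsulfonyl)-4-vinylcyclohexane-1,3-dione (racemic) | CC1(C)C(=O)CCC(C=C)(S(=O)(=O)c2ccccc2)C1=O | intermediate
8 | (3R)-3-hydroxy-2,2-dimethyl-6-(phenylsulfonyl)-6-vinylcyclohexan-1-one, both epimers at C6 | CC1(C)[C@H](O)CCC(C=C)(S(=O)(=O)c2ccccc2)C1=O | intermediate
9 | (1R)-2,2-dimethyl-3-oxo-4-(phenylsulfonyl)-4-vinylcyclohexyl chloromethanesulfonate, both epimers at C4 | CC1(C)[C@H](OS(=O)(=O)CCl)CCC(C=C)(S(=O)(=O)c2ccccc2)C1=O | intermediate
10 | (3S)-3-bromo-2,2-dimethyl-6-(phenylsulfonyl)-6-vinylcyclohexan-1-one, both epimers at C6 | CC1(C)[C@@H](Br)CCC(C=C)(S(=O)(=O)c2ccccc2)C1=O | intermediate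
11 | (5S)-5-bromo-6,6-dimethyl-2-vinylcyclohex-2-en-1-one | CC1(C)[C@@H](Br)CC=C(C=C)C1=O | intermediate
12 | {[(3S,5S)-5-bromo-3-chloro-6,6-dimethyl-2-vinylcyclohex-1-en-1-yl]oxy}trimethylsilane | CC1(C)[C@@H](Br)C[C@H](Cl)C(C=C)=C1O[Si](C)(C)C | intermediate
13 | (2Z,3S,5S)-5-bromo-2-(2-bromoethylidene)-3-chloro-6,6-dimethylcyclohexan-1-one (CH2Br anti to the carbonyl carbon) | CC1(C)[C@@H](Br)C[C@H](Cl)/C(=C\CBr)C1=O | intermediate
14 | (1R,2Z,3S,5S)-5-bromo-2-(2-bromoethylidene)-3-chloro-6,6-dimethylcyclohexan-1-ol | CC1(C)[C@@H](Br)C[C@H](Cl)/C(=C\CBr)[C@H]1O | intermediate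
15 | (1S,2E,3S,5S)-5-bromo-2-(2-bromoethylidene)-1,3-dichloro-4,4-dimethylcyclohexane | CC1(C)[C@@H](Br)C[C@H](Cl)/C(=C\CBr)[C@@H]1Cl | target

Total step count: 9. Longest linear sequence: 9 steps (1 to 15 through steps 1–9); the second starting material 4 enters at step 2.

The three steps most likely to fail

Step 2. After the Michael addition the tertiary allylic sulfonyl carbanion may be too hindered to acylate an ester that sits next to a quaternary carbon, so that only the open-chain adduct is recovered on quenching. Anionic oligomerisation of the diene may also outrun the addition. The fallback sets out from 4. Its lithium enolate (LiN(iPr)2, THF, −78 °C) is combined with phenyl vinyl sulfone; the same Michael/Dieckmann sequence then runs through a less hindered secondary carbanion and ends in an enolisable product, 2,2-dimethyl-4-(phenylsulfonyl)cyclohexane-1,3-dione F1. The stabilised carbanion of this compound (catalytic DBU, MeCN) is added to phenyl vinyl sulfoxide to give 2,2-dimethyl-4-(phenylsulfonyl)-4-[2-(phenylsulfinyl)ethyl]cyclohexane-1,3-dione F2. Thermal sulfoxide syn-elimination (toluene, 110 °C) unveils the vinyl group, and the fallback comes back to the route at 7.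

Step 7. Chloride addition to the enone is reversible, so 12 may lose chloride again, bromine may enter at the fully substituted α-carbon, or the vinyl enone may dimerise before it is trapped. The fallback sets out from 11. Dry HCl in CH2Cl2 at 0 °C adds across the enone, and the dienol should tautomerise to the conjugated ketone (2Z,3S,5S)-5-bromo-3-chloro-2-ethylidene-6,6-dimethylcyclohexan-1-one F3. Wohl–Ziegler bromination of its allylic methyl group (NBS, AIBN, PhCF3, 80 °C) then gives 13, where the fallback rejoins the route.

Step 9. Backside attack at a carbon next to the quaternary centre and syn to the axial C4 chloride may be slow, so that ionisation with allylic transposition takes over, and chloride may exchange the primary allylic bromide. The fallback sets out from 13 and reverses the stereochemical plan. A bulky hydride (iBu2AlH, toluene, −78 °C) should attack from the equatorial side and give the axial alcohol (1S,2Z,3S,5S)-5-bromo-2-(2-bromoethylidene)-3-chloro-6,6-dimethylcyclohexan-1-ol F4. SOCl2 in Et2O without base then converts it through the chlorosulfite with internal return (retention), and the fallback reaches the route again at 15.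

Further compounds
F1 | step 2 | 2,2-dimethyl-4-(phenylsulfonyl)cyclohexane-1,3-dione (racemic) | CC1(C)C(=O)CCC(S(=O)(=O)c2ccccc2)C1=O
F2 | step 2 | 2,2-dimethyl-4-(phenylsulfonyl)-4-[2-(phenylsulfinyl)ethyl]cyclohexane-1,3-dione (mixture of stereoisomers) | CC1(C)C(=O)CCC(CCS(=O)c2ccccc2)(S(=O)(=O)c3ccccc3)C1=O
F3 | step 7 | (2Z,3S,5S)-5-bromo-3-chloro-2-ethylidene-6,6-dimethylcyclohexan-1-one | CC1(C)[C@@H](Br)C[C@H](Cl)/C(=C\C)C1=O
F4 | step 9 | (1S,2Z,3S,5S)-5-bromo-2-(2-bromoethylidene)-3-chloro-6,6-dimethylcyclohexan-1-ol | CC1(C)[C@@H](Br)C[C@H](Cl)/C(=C\CBr)[C@@H]1O
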